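All compound numbers are those of the steps below. Positions are given in germacrane numbering (ring C1–C10, lactone carbons C11–C13).

## Analysis of the target

Compound 34 is a germacranolide: a ten-membered carbocycle (C1–C10) fused at C6–C7 to an α-methylene-γ-butyrolactone (O–C6, C7–C11, C12=O, C11=C13). The carbocycle holds a Z trisubstituted olefin C1=C10 and an E trisubstituted olefin C4=C5. There are four stereocentres (2R, 6R, 7S, 9S): the lactone is trans-fused, and in a flat projection the C2 oxygen, the C9 oxygen and the C7–C11 bond lie on one face, with the C6 oxygen on the other. C2 carries a free allylic hydroxyl; C9 carries an ester of (Z)-2-(hydroxymethyl)but-2-enoic acid, whose methyl group is cis to the carbonyl (the less stable, angelate-type geometry). The sensitive groups are the exo-methylene lactone (conjugate addition, base), the Z acrylate ester (isomerisation), the two allylic C–O bonds (ionisation, acyl migration between O2 and O9) and the 1,5-diene in a medium ring (acid-induced transannular reactions). The hard points are the medium-ring closure, the Z geometry of a trisubstituted ring olefin, the trans ring fusion with the right sense towards two remote carbinols, and telling apart two similar secondary allylic oxygens. The strategy rests on the fact that O2 and O9 flank the Z-C1=C10 olefin in a syn 1,4-relationship: an O–Si–O bridge between them places C1=C10 in a seven-membered ring (Si, O, C2, C1, C10, C9, O), in which only the Z olefin can exist.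

## Retrosynthetic reasoning

C9 ester. The acyl–O9 bond of 34 is cut first, giving alcohol 26 (C2 silylated) and acid 31 (primary hydroxyl silylated). The Z acrylate and its free hydroxyl are the most fragile part, so they arrive last. Forward, a hindered allylic carbinol must be acylated without Z-to-E leakage, and one desilylation then frees both hydroxyls.

C2/C9 differentiation. Alcohol 26 comes from diol 25 by silylation of the less hindered C2 hydroxyl, and 25 from silaketal 24 by cutting both Si–O bonds. Up to this point the two carbinols travel as one unit.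

C6–C7 bond and lactone C12–O bond. Lactone 24 is opened to enal-bromide 21. This cut removes both remaining stereocentres, the medium ring and the exo-methylene lactone in one operation. Forward, an allylchromium generated at C13 attacks the C6 aldehyde through C7 in a six-membered chair. A trans lactone requires C5 and C8 both equatorial, hence C8 trans to C13 on the C7=C11 olefin, i.e. C8 cis to the ester. The thermodynamic geometry that Baylis–Hillman-type chemistry delivers (C8 cis to C13) would lead to the cis lactone if the geometry is retained, so it is not used. Enal-bromide 21 goes back through 20 and 19 to alcohol 18 by functional-group changes only (C6 ether to aldehyde, C13 hydroxyl to bromide).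

C1=C10 bond (key cut). Silaketal 18 is opened across C1=C10 to diene 17, whose C1 vinyl and C10 isopropenyl groups are held 1,6 to each other by the O–Si–O bridge. Cutting here is the only way to get the Z trisubstituted olefin by ring size alone, and it joins the two halves of the molecule.

Acrylate unit. A free C9 hydroxyl next to the required acrylate geometry would close a six-membered lactone, and a silyl ether at C13 would later have to be removed beside the silaketal. Therefore 17 is derived from ynoate 15 by cis hydrometalation and hydroxymethylation at C11 (sets C8 cis to the ester, leaves C13–OH free), after C9–O is already on silicon. Ynoate 15 comes from terminal alkyne 13 by cutting C11–C12.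

Si–O bonds. Alkyne 13 is cut at both Si–O bonds into alcohol 7 (C1–C6), alcohol 10 (C7–C11 with C14) and dichlorosilane 11. The two carbinol centres are thus made separately and cannot influence each other.

Fragment 1. Alcohol 7 goes back to epoxide 6 (vinyl carbinol from a terminal epoxide plus one carbon). Epoxide 6 goes back to chlorohydrin diol 4; closing the epoxide removes the secondary hydroxyl, so the primary one can be etherified without any differentiation. Diol 4 comes from alkyne 2 by syn methyl-metalation and one-carbon trapping, which fixes E-C4=C5. Alkyne 2 comes from 1, which supplies C2 with its configuration from the chiral pool. An aldehyde route to C2 is avoided because the aldehyde would be β,γ-unsaturated and prone to move into conjugation.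

Fragment 2. Alcohol 10 is cut at C8–C9 into enal 8 and a three-carbon propargyl unit; a catalyst sets C9.

Side chain. Acid 31 goes back through 30 and 29 to ynoate 27 by the same cis hydrometalation and hydroxymethylation, which gives the Z geometry directly.

## Alternatives that were turned down

Alternative 1: The lactone is taken from the chiral pool and C7–C8 and C11–C13 are cut around it. Forward, the lithium enolate of S-tert-butyl thioacetate A2 adds to C7 of the butenolide A1 anti to its C6 substituent, and the lactone enolate is trapped at C11 by the iminium salt A3, giving the trans,trans lactone A4 with the methylene masked as a Mannich base. In its favour: C6 and C7 are set with dependable substrate control from a fixed centre, which is stronger than the macrocyclic face selection the chosen route needs, and the masked methylene survives long sequences, whereas the chosen route exposes the methylene lactone through its last seven steps. Against it: A4 holds only C5–C9 and C11–C13. The ten-membered ring, both trisubstituted olefins and the C2 and C9 carbinols are all still to come; the thioester carbon must become the 9S carbinol bearing a Z trisubstituted alkenyl group without a good control element; and a separate macrocyclisation is still required. The chosen strategy gives the Z olefin and both carbinols in one tethered unit and closes the ring while making the lactone, in fewer steps.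

Alternative 2: The transannular C4–C9 bond is cut, so the ten-membered ring comes from the trans-decalin A5. Forward, base generates the C9 alkoxide, the C4–C9 bond breaks as the C5 mesylate leaves, and the dienone A6 results. In its favour: no macrocyclisation is needed, the E-C4=C5 geometry follows stereospecifically from the antiperiplanar arrangement, and the Z-C1=C10 olefin is carried over from a cyclohexene. On ring formation and on C4=C5 geometry this is stronger than the chosen plan, which must close a medium ring under high dilution. Against it: A5 needs six stereocentres, three of which are destroyed in the key step, so the preparation is long and linear. After fragmentation C9 is a ketone in a flexible Z-enone and has to be reduced to the 9S alcohol with uncertain face selectivity; C12 is still at the alcohol level; and a base-sensitive enone sits in a 1,5-diene. The chosen strategy makes C9 once, as a carbinol of fixed configuration, and uses the C2/C9 pair constructively.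

Alternative 3: The C5–C6 bond is cut. Forward, the E-alkenyl iodide of the seco-aldehyde A7 is converted by divalent chromium with nickel catalysis into an alkenylchromium that adds to the C6 aldehyde; the alkoxide lactonises onto the C12 ester to give A8, which lacks the exo-methylene. In its favour: it equals the chosen route in using a chromium macrocyclisation that also closes the lactone, and it is stronger in two respects: the alkenyl iodide keeps its geometry, and no activated allylic bromide of defined geometry is needed. The methylene is also absent until late. Against it: C6 is created by addition to an α-stereogenic aldehyde with no cyclic transition state linking it to C7, and C7 bears two similar CH2 branches, so both ring fusions are expected. The α-formyl centre of A7 is epimerisable; A7 still needs the Z-C1=C10 unit; and the methylene must be added afterwards by enolate chemistry on a lactone carrying two allylic oxygen functions. The chosen allylchromium closure ties C6 to C7 through one chair transition state and delivers the methylene directly.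

Key step: step 9

Remark: the C7=C11 olefin is built with C8 cis to the ester and the C13 hydroxyl is carried unprotected, because a closed allylchromium transition state gives the trans lactone only from this geometry and no silyl ether then has to be removed beside the silaketal. PMB = 4-methoxybenzyl, TBS = tert-butyldimethylsilyl, TES = triethylsilyl.

Step 1
Reactants: 1 (2R)-2-(chloromethyl)oxirane [(R)-epichlorohydrin]
Product: 2 (2R)-1-chloropent-4-yn-2-ol
Conditions: HC≡CH, n-BuLi, THF, −78 °C; BF3·OEt2, then 1, −78 °C; aq. NH4Cl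
Reagents that add atoms: acetylene C#C (used as LiC≡CH)
Why: BF3-promoted opening of a terminal epoxide by an alkynyllithium (Yamaguchi-type alkynylation) occurs at the unsubstituted ring carbon and is faster than displacement of the primary chloride; the stereocentre is not touched, so 2 stays R.

Step 2
Reactants: 2 (2R)-1-chloropent-4-yn-2-ol
Product: 4 (2E,5R)-6-chloro-3-methylhex-2-ene-1,5-diol, via alkenylalane 3 (not isolated)
Conditions: Me3Al, Cp2ZrCl2 (cat.), CH2Cl2, 0 °C → rt; then n-BuLi, THF, −78 → 0 °C; (CH2O)n, rt; aq. KNaC4H4O6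
Reagents that add atoms: trimethylaluminium C[Al](C)C; formaldehyde (as paraformaldehyde) C=O
Why: Zirconium-catalysed methylalumination of the terminal alkyne (Negishi carboalumination) adds CH3 and Al syn with CH3 on the internal carbon, which fixes E-C4=C5; the derived alanate is hydroxymethylated at C5 with retention. The carbinol rides as its aluminium alkoxide and the primary chloride is inert.

Step 3
Reactants: 4 (2E,5R)-6-chloro-3-methylhex-2-ene-1,5-diol
Product: 6 (2R)-2-{(2E)-4-[(4-methoxyphenyl)methoxy]-2-methylbut-2-en-1-yl}oxirane, via epoxy alkoxide 5 (not isolated)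
Conditions: NaH, THF/DMF, 0 °C → rt; then PMBCl, Bu4NI (cat.), rt
Reagents that add atoms: 4-methoxybenzyl chloride COc1ccc(CCl)cc1
Why: The secondary alkoxide closes onto the neighbouring CH2Cl (intramolecular Williamson reaction) without touching the stereocentre, which removes the only secondary hydroxyl; the remaining primary alkoxide is then benzylated (Williamson ether synthesis), so no hydroxyl differentiation is needed.

Step 4
Reactants: 6 (2R)-2-{(2E)-4-[(4-methoxyphenyl)methoxy]-2-methylbut-2-en-1-yl}oxirane
Product: 7 (3R,5E)-7-[(4-methoxyphenyl)methoxy]-5-methylhepta-1,5-dien-3-ol (fragment 1)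
Conditions: Me3S+ I−, n-BuLi, THF, −10 °C → rt
Reagents that add atoms: trimethylsulfonium iodide C[S+](C)C.[I-]
Why: Dimethylsulfonium methylide opens the terminal epoxide at CH2 and the β-alkoxy sulfonium salt loses Me2S under the excess ylide (one-carbon homologation of an epoxide to an allylic alcohol); the carbinol carbon is untouched, so C2 is R.

Step 5
Reactants: 8 2-methylprop-2-enal (methacrolein)
Product: 10 (3S)-2-methylhex-1-en-5-yn-3-ol (fragment 2 precursor), via borate ester 9 (not isolated)
Conditions: allenyl-B(pin), (S)-3,3′-bis(2,4,6-triisopropylphenyl)-1,1′-binaphthyl-2,2′-diyl hydrogen phosphate (5 mol %), 4 Å MS, toluene, −20 °C; aqueous work-up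
Reagents that add atoms: allenylboronic acid pinacol ester C=C=CB1OC(C)(C)C(C)(C)O1
Why: Chiral phosphoric acid-catalysed propargylation of an aldehyde by an allenylboronate through a closed six-membered transition state (SE2′). The (R)-acid is taken to direct attack to the Re face of aryl and alkenyl aldehydes, so the (S)-acid is chosen for the S carbinol at C9; the B–O bond of 9 is hydrolysed on work-up.

Step 6
Reactants: 10 (3S)-2-methylhex-1-en-5-yn-3-ol; 11 dichlorodi(propan-2-yl)silane; 7 (3R,5E)-7-[(4-methoxyphenyl)methoxy]-5-methylhepta-1,5-dien-3-ol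
Product: 13 {[(3R,5E)-7-[(4-methoxyphenyl)methoxy]-5-methylhepta-1,5-dien-3-yl]oxy}{[(3S)-2-methylhex-1-en-5-yn-3-yl]oxy}di(propan-2-yl)silane, via chlorosilane 12 (not isolated)
Conditions: 10, 11, imidazole, CH2Cl2, 0 °C; then 7, imidazole, DMF, rt
Reagents that add atoms: none
Why: Stepwise silylation: the first chloride of 11 is displaced much faster than the second, so the more hindered carbinol 10 stops at the monochlorosilane 12, which then silylates the less hindered carbinol 7 (mixed silaketal formation). Neither stereocentre is involved.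

Step 7
Reactants: 13 mixed silaketal alkyne
Product: 15 methyl (5S)-5-{[{[(3R,5E)-7-[(4-methoxyphenyl)methoxy]-5-methylhepta-1,5-dien-3-yl]oxy}di(propan-2-yl)silyl]oxy}-6-methylhept-6-en-2-ynoate, via lithium acetylide 14 (not isolated)
Conditions: n-BuLi, THF, −78 °C; ClCO2Me, −78 → 0 °C
Reagents that add atoms: methyl chloroformate COC(=O)Cl
Why: Deprotonation of the terminal alkyne and C-acylation of the lithium acetylide by a chloroformate; the hindered dialkoxysilane, the PMB ether and the olefins are inert to n-BuLi at −78 °C for the short time needed.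

Step 8
Reactants: 15 silaketal ynoate
Product: 17 methyl (2Z,5S)-2-(hydroxymethyl)-5-{[{[(3R,5E)-7-[(4-methoxyphenyl)methoxy]-5-methylhepta-1,5-dien-3-yl]oxy}di(propan-2-yl)silyl]oxy}-6-methylhepta-2,6-dienoate, via alkenylalane 16 (not isolated)
Conditions: i-Bu2AlH, HMPA, THF, 0 °C; then HCHO (gas from (CH2O)n), 0 °C → rt; aq. KNaC4H4O6
Reagents that add atoms: formaldehyde C=O
Why: Conjugate hydroalumination of a 2-alkynoate by i-Bu2AlH–HMPA gives the α-alumino acrylate (aluminium allenolate), which adds to formaldehyde at C11 from the side of the C7 hydrogen, so C8 ends up cis to the ester (Z), i.e. trans to C13 as the later allylation requires. HMPA suppresses 1,2-reduction of the ester, and the cis hydroxy ester cannot lactonise because O9 is already on silicon.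

Step 9
Reactants: 17 tethered diene
Product: 18 methyl (2Z)-2-(hydroxymethyl)-4-[(4S,7R)-7-{(2E)-4-[(4-methoxyphenyl)methoxy]-2-methylbut-2-en-1-yl}-5-methyl-2,2-di(propan-2-yl)-4,7-dihydro-1,3,2-dioxasilepin-4-yl]but-2-enoate
Conditions: (H2IMes)(PCy3)Cl2Ru=CHPh (second-generation Grubbs catalyst, 10 mol %), CH2Cl2 (0.005 M), 40 °C
Reagents that add atoms: none
Why: The benzylidene of the catalyst exchanges onto the monosubstituted C1 vinyl group, the new alkylidene adds to the C10 isopropenyl olefin held nearby by the O–Si–O bridge, and cycloreversion of the ruthenacyclobutane releases the cyclic olefin and Ru=CH2, which carries the chain with loss of ethylene (Chauvin mechanism). The closest known reaction type is the ring-closing metathesis of temporarily silicon-tethered bis(allyloxy)silanes to 4,7-dihydro-1,3,2-dioxasilepines, including cases with one 1,1-disubstituted olefin. The one ring closed is seven-membered (Si, two O, C2, C1, C10, C9) and is formed by ring-closing olefin metathesis between the two terminal olefins. No stereocentre is created; the new element is the C1=C10 geometry, and a seven-membered ring can hold only the cis olefin, so C2 and C9 end up cis (Z). Site selectivity among five olefins is needed: E-C4=C5 and Z-C7=C11 are trisubstituted (the latter also electron-poor) and could only be engaged through four- or eight-membered rings, so only the 1,6-diene across silicon closes. Ring closure must outrun dimerisation through the vinyl group; the two isopropyl groups on silicon and high dilution favour closure. The C2 and C9 configurations, the free C13 hydroxyl and the PMB ether are not affected.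

Step 10
Reactants: 18 seven-membered silaketal alcohol
Product: 19 methyl (2E)-2-(bromomethyl)-4-[(4S,7R)-7-{(2E)-4-[(4-methoxyphenyl)methoxy]-2-methylbut-2-en-1-yl}-5-methyl-2,2-di(propan-2-yl)-4,7-dihydro-1,3,2-dioxasilepin-4-yl]but-2-enoate
Conditions: CBr4, PPh3, CH2Cl2, −20 → 0 °C
Reagents that add atoms: carbon tetrabromide BrC(Br)(Br)Br
Why: Appel bromination of a primary allylic alcohol by SN2 displacement of the alkoxyphosphonium ion; neutral conditions and low temperature are chosen to avoid SN2′ scrambling of the C7=C11 geometry and to spare the silaketal (the descriptor changes to E only because CH2Br outranks the ester).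

Step 11
Reactants: 19 allylic bromide
Product: 20 methyl (2E)-2-(bromomethyl)-4-[(4S,7R)-7-[(2E)-4-hydroxy-2-methylbut-2-en-1-yl]-5-methyl-2,2-di(propan-2-yl)-4,7-dihydro-1,3,2-dioxasilepin-4-yl]but-2-enoate
Conditions: 2,3-dichloro-5,6-dicyano-1,4-benzoquinone (DDQ), CH2Cl2/pH 7 buffer, 0 °C
Reagents that add atoms: none
Why: Oxidative cleavage of the PMB ether by DDQ (hydride abstraction to the oxocarbenium ion, hydrolysis); buffered two-phase conditions leave the silaketal, the allylic bromide and the olefins untouched.

Step 12
Reactants: 20 allylic alcohol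
Product: 21 methyl (2E)-2-(bromomethyl)-4-[(4S,7R)-5-methyl-7-[(2E)-2-methyl-4-oxobut-2-en-1-yl]-2,2-di(propan-2-yl)-4,7-dihydro-1,3,2-dioxasilepin-4-yl]but-2-enoate
Conditions: MnO2, CH2Cl2, rt
Reagents that add atoms: none
Why: MnO2 oxidation of the only allylic alcohol to the E enal under neutral heterogeneous conditions; no acid or base is present that could move the olefins or open the silaketal.

Step 13
Reactants: 21 enal-bromide
Product: 24 (2R,6R,7S,9S)-2,9-[di(propan-2-yl)silanediylbis(oxy)]germacra-1(10)Z,4E,11(13)-trien-12,6-olide, via allylchromium 22 (not isolated), via chromium alkoxide 23 (not isolated)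
Conditions: CrCl2 (excess), THF (0.003 M, slow addition of 21), rt
Reagents that add atoms: none
Why: Two equivalents of CrCl2 (divalent chromium) reduce the allylic bromide to the trivalent allylchromium 22, which adds through C7 to the C6 aldehyde in a chair six-membered transition state (Nozaki–Hiyama allylation, intramolecular Barbier type); with C8 trans to C13 and C5 equatorial the new centres are anti, and alkoxide 23 closes onto the methyl ester to give the trans-fused α-methylene lactone. The sense relative to C9 is under substrate control by the silaketal-bridged ring; the isomer needed keeps the C7–C11 bond on the face of the two silaketal oxygens, and this is the least secure element of the step.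

Step 14
Reactants: 24 silaketal lactone
Product: 25 (2R,6R,7S,9S)-2,9-dihydroxygermacra-1(10)Z,4E,11(13)-trien-12,6-olide
Conditions: HF·pyridine, pyridine, THF, 0 °C → rt
Reagents that add atoms: none
Why: Fluoride-induced cleavage of both Si–O bonds of the dialkoxysilane (desilylation); the buffered reagent is non-basic, so the methylene lactone and the allylic alcohols should survive.

Step 15
Reactants: 25 diol
Product: 26 (2R,6R,7S,9S)-2-[(tert-butyldimethylsilyl)oxy]-9-hydroxygermacra-1(10)Z,4E,11(13)-trien-12,6-olide
Conditions: TBSCl, imidazole, DMF, 0 °C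
Reagents that add atoms: tert-butyldimethylsilyl chloride CC(C)(C)[Si](C)(C)Cl
Why: Sterically controlled monosilylation: the C2 hydroxyl is flanked by CH= and CH2, the C9 hydroxyl by the methyl-bearing C10, so the bulky silyl chloride should react first at C2.

Step 16
Reactants: 27 methyl but-2-ynoate
Product: 29 methyl (2Z)-2-(hydroxymethyl)but-2-enoate, via alkenylalane 28 (not isolated)
Conditions: i-Bu2AlH, HMPA, THF, 0 °C; then HCHO (gas from (CH2O)n), 0 °C → rt; aq. KNaC4H4O6
Reagents that add atoms: formaldehyde C=O
Why: Same conjugate hydroalumination and hydroxymethylation as in step 8; attack of formaldehyde anti to the β-methyl group places the methyl cis to the ester (Z).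

Step 17
Reactants: 29 methyl (2Z)-2-(hydroxymethyl)but-2-enoate
Product: 30 methyl (2Z)-2-{[(tert-butyldimethylsilyl)oxy]methyl}but-2-enoate
Conditions: TBSCl, imidazole, CH2Cl2, 0 °C → rt
Reagents that add atoms: tert-butyldimethylsilyl chloride CC(C)(C)[Si](C)(C)Cl
Why: Standard silylation of a primary alcohol; no base strong enough to isomerise the olefin is present.

Step 18
Reactants: 30 silyl ether ester
Product: 31 (2Z)-2-{[(tert-butyldimethylsilyl)oxy]methyl}but-2-enoic acid
Conditions: LiOH, THF/H2O, 0 °C → rt; then 1 M HCl to pH 4, 0 °C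
Reagents that add atoms: lithium hydroxide [Li+].[OH-]
Why: Saponification of the methyl ester; hydroxide attacks the ester carbonyl rather than the hindered β-carbon, so the Z geometry and the silyl ether should be kept, and the brief cold acidification spares the TBS ether.

Step 19
Reactants: 31 (2Z)-2-{[(tert-butyldimethylsilyl)oxy]methyl}but-2-enoic acid; 26 C2 silyl ether alcohol
Product: 33 (2R,6R,7S,9S)-2-[(tert-butyldimethylsilyl)oxy]-9-{[(2Z)-2-{[(tert-butyldimethylsilyl)oxy]methyl}but-2-enoyl]oxy}germacra-1(10)Z,4E,11(13)-trien-12,6-olide, via mixed anhydride 32 (not isolated)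
Conditions: 2,4,6-Cl3C6H2COCl, Et3N, toluene, rt; then 26, DMAP, toluene, rt
Reagents that add atoms: none
Why: Yamaguchi esterification: DMAP transfers the acrylate acyl group of mixed anhydride 32, the trichlorobenzoyl carbonyl being blocked by its ortho chlorines, to the hindered C9 hydroxyl; a non-polar solvent and room temperature limit Z-to-E isomerisation of the angelate-type acyl group and addition to the methylene lactone.

Step 20
Reactants: 33 bis-silyl ether
Product: 34 (2R,6R,7S,9S)-2-hydroxy-9-{[(2Z)-2-(hydroxymethyl)but-2-enoyl]oxy}germacra-1(10)Z,4E,11(13)-trien-12,6-olide (CNP0273961.1)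
Conditions: HF·pyridine, pyridine, THF, 0 °C → rt
Reagents that add atoms: none
Why: Desilylation of the primary and the secondary TBS ether under buffered, non-basic fluoride conditions, which should avoid acyl migration from O9 to O2 and addition to the methylene lactone.

Compound list

1 | (2R)-2-(chloromethyl)oxirane | ClC[C@H]1CO1 | starting material
2 | (2R)-1-chloropent-4-yn-2-ol | ClC[C@H](O)CC#C | intermediate
3 | [(1E,4R)-5-chloro-4-(dimethylalumanyloxy)-2-methylpent-1-en-1-yl]dimethylalumane | ClC[C@H](O[Al](C)C)C/C(C)=C/[Al](C)C | intermediate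
4 | (2E,5R)-6-chloro-3-methylhex-2-ene-1,5-diol | ClC[C@H](O)C/C(C)=C/CO | intermediate
5 | sodium (2E)-3-methyl-4-[(2R)-oxiran-2-yl]but-2-en-1-olate | C1O[C@@H]1C/C(C)=C/C[O-].[Na+] | intermediate
6 | (2R)-2-{(2E)-4-[(4-methoxyphenyl)methoxy]-2-methylbut-2-en-1-yl}oxirane | C1O[C@@H]1C/C(C)=C/COCc2ccc(OC)cc2 | intermediate
7 | (3R,5E)-7-[(4-methoxyphenyl)methoxy]-5-methylhepta-1,5-dien-3-ol | C=C[C@H](O)C/C(C)=C/COCc1ccc(OC)cc1 | intermediate
8 | 2-methylprop-2-enal | C=C(C)C=O | starting material
9 | 4,4,5,5-tetramethyl-2-{[(3S)-2-methylhex-1-en-5-yn-3-yl]oxy}-1,3,2-dioxaborolane | C=C(C)[C@@H](OB1OC(C)(C)C(C)(C)O1)CC#C | intermediate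
10 | (3S)-2-methylhex-1-en-5-yn-3-ol | C=C(C)[C@@H](O)CC#C | intermediate
11 | dichlorodi(propan-2-yl)silane | CC(C)[Si](Cl)(Cl)C(C)C | starting material
12 | chloro{[(3S)-2-methylhex-1-en-5-yn-3-yl]oxy}di(propan-2-yl)silane | C=C(C)[C@@H](O[Si](Cl)(C(C)C)C(C)C)CC#C | intermediate
13 | {[(3R,5E)-7-[(4-methoxyphenyl)methoxy]-5-methylhepta-1,5-dien-3-yl]oxy}{[(3S)-2-methylhex-1-en-5-yn-3-yl]oxy}di(propan-2-yl)silane | C=C[C@H](O[Si](C(C)C)(C(C)C)O[C@H](C(C)=C)CC#C)C/C(C)=C/COCc1ccc(OC)cc1 | intermediate
14 | lithium acetylide of 13 | C=C[C@H](O[Si](C(C)C)(C(C)C)O[C@H](C(C)=C)CC#C[Li])C/C(C)=C/COCc1ccc(OC)cc1 | intermediate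
15 | methyl (5S)-5-{[{[(3R,5E)-7-[(4-methoxyphenyl)methoxy]-5-methylhepta-1,5-dien-3-yl]oxy}di(propan-2-yl)silyl]oxy}-6-methylhept-6-en-2-ynoate | C=C[C@H](O[Si](C(C)C)(C(C)C)O[C@H](C(C)=C)CC#CC(=O)OC)C/C(C)=C/COCc1ccc(OC)cc1 | intermediate
16 | methyl 2-[bis(2-methylpropyl)alumanyl] analogue of 17 (Al at C11, trans to C8) | C=C[C@H](O[Si](C(C)C)(C(C)C)O[C@H](C(C)=C)C/C=C(/[Al](CC(C)C)CC(C)C)C(=O)OC)C/C(C)=C/COCc1ccc(OC)cc1 | intermediate
17 | methyl (2Z,5S)-2-(hydroxymethyl)-5-{[{[(3R,5E)-7-[(4-methoxyphenyl)methoxy]-5-methylhepta-1,5-dien-3-yl]oxy}di(propan-2-yl)silyl]oxy}-6-methylhepta-2,6-dienoate | C=C[C@H](O[Si](C(C)C)(C(C)C)O[C@H](C(C)=C)C/C=C(/CO)C(=O)OC)C/C(C)=C/COCc1ccc(OC)cc1 | intermediate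
18 | methyl (2Z)-2-(hydroxymethyl)-4-[(4S,7R)-7-{(2E)-4-[(4-methoxyphenyl)methoxy]-2-methylbut-2-en-1-yl}-5-methyl-2,2-di(propan-2-yl)-4,7-dihydro-1,3,2-dioxasilepin-4-yl]but-2-enoate | CC(C)[Si]1(C(C)C)O[C@H](C/C(C)=C/COCc2ccc(OC)cc2)/C=C(/C)[C@H](C/C=C(/CO)C(=O)OC)O1 | intermediate
19 | methyl (2E)-2-(bromomethyl)-4-[(4S,7R)-7-{(2E)-4-[(4-methoxyphenyl)methoxy]-2-methylbut-2-en-1-yl}-5-methyl-2,2-di(propan-2-yl)-4,7-dihydro-1,3,2-dioxasilepin-4-yl]but-2-enoate | CC(C)[Si]1(C(C)C)O[C@H](C/C(C)=C/COCc2ccc(OC)cc2)/C=C(/C)[C@H](C/C=C(/CBr)C(=O)OC)O1 | intermediate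
20 | methyl (2E)-2-(bromomethyl)-4-[(4S,7R)-7-[(2E)-4-hydroxy-2-methylbut-2-en-1-yl]-5-methyl-2,2-di(propan-2-yl)-4,7-dihydro-1,3,2-dioxasilepin-4-yl]but-2-enoate | CC(C)[Si]1(C(C)C)O[C@H](C/C(C)=C/CO)/C=C(/C)[C@H](C/C=C(/CBr)C(=O)OC)O1 | intermediate
21 | methyl (2E)-2-(bromomethyl)-4-[(4S,7R)-5-methyl-7-[(2E)-2-methyl-4-oxobut-2-en-1-yl]-2,2-di(propan-2-yl)-4,7-dihydro-1,3,2-dioxasilepin-4-yl]but-2-enoate | CC(C)[Si]1(C(C)C)O[C@H](C/C(C)=C/C=O)/C=C(/C)[C@H](C/C=C(/CBr)C(=O)OC)O1 | intermediate
22 | dichloro(allyl)chromium derived from 21 (Cr on C13) | CC(C)[Si]1(C(C)C)O[C@H](C/C(C)=C/C=O)/C=C(/C)[C@H](C/C=C(/C[Cr](Cl)Cl)C(=O)OC)O1 | intermediate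
23 | dichlorochromium 6-alkoxide of methyl (2R,6R,7S,9S)-6-hydroxy-2,9-[di(propan-2-yl)silanediylbis(oxy)]germacra-1(10)Z,4E,11(13)-trien-12-oate | COC(=O)C(=C)[C@@H]1C[C@@H]2O[Si](C(C)C)(C(C)C)O[C@H](C/C(C)=C/[C@H]1O[Cr](Cl)Cl)/C=C\2C | intermediate
24 | (2R,6R,7S,9S)-2,9-[di(propan-2-yl)silanediylbis(oxy)]germacra-1(10)Z,4E,11(13)-trien-12,6-olide | C=C1C(=O)O[C@@H]2/C=C(\C)C[C@@H]3/C=C(/C)[C@H](C[C@@H]12)O[Si](C(C)C)(C(C)C)O3 | intermediate
25 | (2R,6R,7S,9S)-2,9-dihydroxygermacra-1(10)Z,4E,11(13)-trien-12,6-olide | C=C1C(=O)O[C@@H]2/C=C(\C)C[C@@H](O)/C=C(/C)[C@@H](O)C[C@@H]12 | intermediate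
26 | (2R,6R,7S,9S)-2-[(tert-butyldimethylsilyl)oxy]-9-hydroxygermacra-1(10)Z,4E,11(13)-trien-12,6-olide | C=C1C(=O)O[C@@H]2/C=C(\C)C[C@@H](O[Si](C)(C)C(C)(C)C)/C=C(/C)[C@@H](O)C[C@@H]12 | intermediate
27 | methyl but-2-ynoate | CC#CC(=O)OC | starting material
28 | methyl (2E)-2-[bis(2-methylpropyl)alumanyl]but-2-enoate | C/C=C(/[Al](CC(C)C)CC(C)C)C(=O)OC | intermediate
29 | methyl (2Z)-2-(hydroxymethyl)but-2-enoate | C/C=C(/CO)C(=O)OC | intermediate
30 | methyl (2Z)-2-{[(tert-butyldimethylsilyl)oxy]methyl}but-2-enoate | C/C=C(/CO[Si](C)(C)C(C)(C)C)C(=O)OC | intermediate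
31 | (2Z)-2-{[(tert-butyldimethylsilyl)oxy]methyl}but-2-enoic acid | C/C=C(/CO[Si](C)(C)C(C)(C)C)C(=O)O | intermediate
32 | (2Z)-2-{[(tert-butyldimethylsilyl)oxy]methyl}but-2-enoic 2,4,6-trichlorobenzoic anhydride | C/C=C(/CO[Si](C)(C)C(C)(C)C)C(=O)OC(=O)c1c(Cl)cc(Cl)cc1Cl | intermediate
33 | (2R,6R,7S,9S)-2-[(tert-butyldimethylsilyl)oxy]-9-{[(2Z)-2-{[(tert-butyldimethylsilyl)oxy]methyl}but-2-enoyl]oxy}germacra-1(10)Z,4E,11(13)-trien-12,6-olide | C=C1C(=O)O[C@@H]2/C=C(\C)C[C@@H](O[Si](C)(C)C(C)(C)C)/C=C(/C)[C@@H](OC(=O)/C(=C\C)CO[Si](C)(C)C(C)(C)C)C[C@@H]12 | intermediate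
34 | (2R,6R,7S,9S)-2-hydroxy-9-{[(2Z)-2-(hydroxymethyl)but-2-enoyl]oxy}germacra-1(10)Z,4E,11(13)-trien-12,6-olide | C=C1C(=O)O[C@@H]2/C=C(\C)C[C@@H](O)/C=C(/C)[C@@H](OC(=O)/C(=C\C)CO)C[C@@H]12 | target

Total step count: 20. Longest linear sequence: 16 steps (steps 1–4, 6–15, 19, 20).

Steps least certain to work

Step 9 (key step). The alkylidene formed at C1 may close only slowly onto the hindered isopropenyl olefin. Intermolecular metathesis through the vinyl groups and hydride-induced migration of the allylic double bonds could then compete, and the free C13 hydroxyl beside the ester may tie up the ruthenium centre. Fallback: set out from 15 and run the ring closure one stage earlier. Compound 15 has no hydroxyl, and its conjugated internal alkyne could interfere only through an eight-membered ring. The same catalyst should give methyl 4-[(4S,7R)-7-{(2E)-4-[(4-methoxyphenyl)methoxy]-2-methylbut-2-en-1-yl}-5-methyl-2,2-di(propan-2-yl)-4,7-dihydro-1,3,2-dioxasilepin-4-yl]but-2-ynoate F1. Hydroalumination with i-Bu2AlH/HMPA and trapping with formaldehyde, as in step 8, then converts F1 into 18, where the route is rejoined.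

Step 13. The two anti transition states may not be well discriminated, because C2 and C9 act on the reacting carbons only through the conformation of the bridged ring. The strain added by the silaketal bridge may also let intermolecular coupling win over closure of the ten-membered ring. Fallback (lactone lock), setting out from 19 and rejoining at 26:
- Aqueous HF in MeCN removes the silylene, and the freed C9 hydroxyl closes onto the cis ester to give (6S)-3-(bromomethyl)-6-{(2Z,4R,6E)-4-hydroxy-8-[(4-methoxyphenyl)methoxy]-6-methylocta-2,6-dien-2-yl}-5,6-dihydro-2H-pyran-2-one F2, in which the C2 hydroxyl is the only free one.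
- TBSOTf/2,6-lutidine gives the C2 silyl ether F3.
- DDQ gives the C6 alcohol F4.
- MnO2 gives the enal F5.
- CrCl2 under high dilution then forms an allylchromium that is endocyclic in the lactone, so C8 is necessarily trans to C13. The C6 aldehyde, tethered through C9, can reach only the C7 face cis to the C9–C10 bond. The first product is the bridged (2R,6R,7S,9S)-2-[(tert-butyldimethylsilyl)oxy]-6-hydroxygermacra-1(10)Z,4E,11(13)-trien-12,9-olide F6 as its chromium alkoxide.
- The C6 alkoxide of F6 is expected to open the six-membered lactone to the five-membered 6,12-olide, releasing the C9 hydroxyl and giving 26 directly.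

This detour also makes steps 14 and 15 unnecessary.

Step 15. The rate difference between the two secondary allylic hydroxyls may be too small, so that mono- and bis-silylation overlap. Fallback, setting out from 25 and rejoining at 26: TESOTf/2,6-lutidine gives the 2,9-bis(triethylsilyl) ether F7. Brief PPTS/MeOH at low temperature solvolyses the less hindered C2 silyl ether to the 9-triethylsilyl ether F8 (over- or under-reacted material returns to F7 or 25). TBSOTf/2,6-lutidine gives the 2-TBS-9-TES ether F9, and PPTS/MeOH then removes the far more labile triethylsilyl group to give 26.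

Step 8. The ester may suffer over-reduction, the aluminium allenolate may be captured inefficiently because formaldehyde polymerises, and the geometry may erode if the allenolate is protonated and re-formed. Fallback, setting out from 15 and rejoining at 17: syn hydrostannation with Bu3SnH and the zerovalent palladium complex Pd(PPh3)4 gives the α-stannyl acrylate, methyl (2E,5S)-2-(tributylstannyl)-5-(silaketal-oxy)-6-methylhepta-2,6-dienoate F10 (C8 cis to the ester). I2 gives the corresponding (2E)-2-iodo ester F11, and Stille coupling of F11 with Bu3SnCH2OH under Pd(PPh3)4 gives 17.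

Further compounds

F1 | step 9 | methyl 4-[(4S,7R)-7-{(2E)-4-[(4-methoxyphenyl)methoxy]-2-methylbut-2-en-1-yl}-5-methyl-2,2-di(propan-2-yl)-4,7-dihydro-1,3,2-dioxasilepin-4-yl]but-2-ynoate | CC(C)[Si]1(C(C)C)O[C@H](C/C(C)=C/COCc2ccc(OC)cc2)/C=C(/C)[C@H](CC#CC(=O)OC)O1
F2 | step 13 | (6S)-3-(bromomethyl)-6-{(2Z,4R,6E)-4-hydroxy-8-[(4-methoxyphenyl)methoxy]-6-methylocta-2,6-dien-2-yl}-5,6-dihydro-2H-pyran-2-one | BrCC1=CC[C@H](OC1=O)/C(C)=C\[C@H](O)C/C(C)=C/COCc2ccc(OC)cc2
F3 | step 13 | (6S)-3-(bromomethyl)-6-{(2Z,4R,6E)-4-[(tert-butyldimethylsilyl)oxy]-8-[(4-methoxyphenyl)methoxy]-6-methylocta-2,6-dien-2-yl}-5,6-dihydro-2H-pyran-2-one | BrCC1=CC[C@H](OC1=O)/C(C)=C\[C@H](O[Si](C)(C)C(C)(C)C)C/C(C)=C/COCc2ccc(OC)cc2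
F4 | step 13 | (6S)-3-(bromomethyl)-6-{(2Z,4R,6E)-4-[(tert-butyldimethylsilyl)oxy]-8-hydroxy-6-methylocta-2,6-dien-2-yl}-5,6-dihydro-2H-pyran-2-one | BrCC1=CC[C@H](OC1=O)/C(C)=C\[C@H](O[Si](C)(C)C(C)(C)C)C/C(C)=C/CO
F5 | step 13 | (2E,5R,6Z)-7-[(2S)-5-(bromomethyl)-6-oxo-3,6-dihydro-2H-pyran-2-yl]-5-[(tert-butyldimethylsilyl)oxy]-3-methylocta-2,6-dienal | BrCC1=CC[C@H](OC1=O)/C(C)=C\[C@H](O[Si](C)(C)C(C)(C)C)C/C(C)=C/C=O
F6 | step 13 | (2R,6R,7S,9S)-2-[(tert-butyldimethylsilyl)oxy]-6-hydroxygermacra-1(10)Z,4E,11(13)-trien-12,9-olide | C=C1C(=O)O[C@H]2C[C@@H]1[C@H](O)/C=C(\C)C[C@@H](O[Si](C)(C)C(C)(C)C)/C=C\2C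
F7 | step 15 | (2R,6R,7S,9S)-2,9-bis[(triethylsilyl)oxy]germacra-1(10)Z,4E,11(13)-trien-12,6-olide | C=C1C(=O)O[C@@H]2/C=C(\C)C[C@@H](O[Si](CC)(CC)CC)/C=C(/C)[C@@H](O[Si](CC)(CC)CC)C[C@@H]12
F8 | step 15 | (2R,6R,7S,9S)-2-hydroxy-9-[(triethylsilyl)oxy]germacra-1(10)Z,4E,11(13)-trien-12,6-olide | C=C1C(=O)O[C@@H]2/C=C(\C)C[C@@H](O)/C=C(/C)[C@@H](O[Si](CC)(CC)CC)C[C@@H]12
F9 | step 15 | (2R,6R,7S,9S)-2-[(tert-butyldimethylsilyl)oxy]-9-[(triethylsilyl)oxy]germacra-1(10)Z,4E,11(13)-trien-12,6-olide | C=C1C(=O)O[C@@H]2/C=C(\C)C[C@@H](O[Si](C)(C)C(C)(C)C)/C=C(/C)[C@@H](O[Si](CC)(CC)CC)C[C@@H]12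
F10 | step 8 | methyl (2E,5S)-5-{[{[(3R,5E)-7-[(4-methoxyphenyl)methoxy]-5-methylhepta-1,5-dien-3-yl]oxy}di(propan-2-yl)silyl]oxy}-6-methyl-2-(tributylstannyl)hepta-2,6-dienoate | C=C[C@H](O[Si](C(C)C)(C(C)C)O[C@H](C(C)=C)C/C=C(/[Sn](CCCC)(CCCC)CCCC)C(=O)OC)C/C(C)=C/COCc1ccc(OC)cc1
F11 | step 8 | methyl (2E,5S)-2-iodo-5-{[{[(3R,5E)-7-[(4-methoxyphenyl)methoxy]-5-methylhepta-1,5-dien-3-yl]oxy}di(propan-2-yl)silyl]oxy}-6-methylhepta-2,6-dienoate | C=C[C@H](O[Si](C(C)C)(C(C)C)O[C@H](C(C)=C)C/C=C(/I)C(=O)OC)C/C(C)=C/COCc1ccc(OC)cc1
A1 | alternative 1 | (5S)-5-{[(tert-butyldiphenylsilyl)oxy]methyl}furan-2(5H)-one | O=C1C=C[C@@H](CO[Si](c2ccccc2)(c2ccccc2)C(C)(C)C)O1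
A2 | alternative 1 | S-tert-butyl ethanethioate | CC(=O)SC(C)(C)C
A3 | alternative 1 | N,N-dimethylmethaniminium iodide | C=[N+](C)C.[I-]
A4 | alternative 1 | trans,trans-trisubstituted lactone with C11 dimethylaminomethyl group and C7 thioester arm | CN(C)C[C@@H]1C(=O)O[C@H](CO[Si](c2ccccc2)(c2ccccc2)C(C)(C)C)[C@H]1CC(=O)SC(C)(C)C
A5 | alternative 2 | trans-fused decalin with C9 tertiary hydroxyl, C5 mesylate, C4 angular methyl, 2-OTBS, 6-OTES and C7 3-(triethylsilyloxy)prop-1-en-2-yl group | CC[Si](CC)(CC)O[C@@H]1[C@@H](OS(C)(=O)=O)[C@]2(C)C[C@@H](O[Si](C)(C)C(C)(C)C)C=C(C)[C@@]2(O)C[C@H]1C(=C)CO[Si](CC)(CC)CC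
A6 | alternative 2 | ten-membered 1(10)Z,4E-dien-9-one carrying the C2, C6 and C7 stereocentres | CC[Si](CC)(CC)O[C@@H]1/C=C(\C)C[C@@H](O[Si](C)(C)C(C)(C)C)/C=C(/C)C(=O)C[C@H]1C(=C)CO[Si](CC)(CC)CC
A7 | alternative 3 | seco-aldehyde: methyl ester with C6 formyl group at C7, E-alkenyl iodide at C5, 2-OTBS and 9-OPMB | I/C=C(\C)C[C@@H](O[Si](C)(C)C(C)(C)C)/C=C(/C)[C@@H](OCc1ccc(OC)cc1)C[C@H](C=O)CC(=O)OC
A8 | alternative 3 | bicyclic trans-lactone lacking the exo-methylene, 2-OTBS, 9-OPMB | O=C1O[C@@H]2/C=C(\C)C[C@@H](O[Si](C)(C)C(C)(C)C)/C=C(/C)[C@@H](OCc3ccc(OC)cc3)C[C@H]2C1
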